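**Plan**

Numbering: ring E (cyclopentenone) has C1 (C=O), C2=C3, C4 (carbinol) and C5 (fusion CH). The naphthalene core of the phenalenone is C1′–C8′: C2′ bears C4, C1′ bears the ketal carbon, C4′/C5′ are the peri pair bridged by ring A, and C6′ bears OH. Ring D consists of C4, C5, the ketal C, C1′ and C2′. Ring F is the 1,3-dioxine.
Retrosynthetic cuts, in order: O–Me and O–Si; ring A at C4′–CH= and at C5′–C(=O), giving an aryl iodide, CO and an ethyne unit; ring D at the ketal C–C1′ bond; ring F at both ketal C–O bonds and at C5–ketal C, giving naphthalene-1,8-diol and CS2; ring E back to a meso epoxide, a diallyl carbinol and methyl 6-methoxy-2-naphthoate.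
Enabling feature: the ketal carbon is bonded to both C5 and the aromatic α-carbon C1′, and C1′ is the ortho neighbour of C2′, which carries C4. Ring D holds only these five atoms, so an aryl group already on C4 can reach, through C1′, an electrophilic dioxine C2 standing on the adjacent C5.
Forward order of rings: E (metathesis), F (double vinylic substitution), D (key step), A (carbonylative alkynylation, then peri hydroarylation). Rings B and C and the second naphthalene are purchased.
Stereochemistry: a chiral lithium amide differentiates the enantiotopic CH2 groups of meso epoxide 7 and makes C4 stereogenic (step 6). C5 follows in step 10 because the D/E bicyclo[3.3.0] unit can only be cis-fused. The ketal carbon is not stereogenic.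

Key step: step 10

Assumption: the sense of induction in step 6 is inferred from the known behaviour of this class of base, whose (S)-form converts cyclohexene oxide and cis-4-silyloxycyclopentene oxides into (S)-configured allylic alcohols. The (R)-diamine is therefore used, and if the aryl group reverses the sense, the equally available (S)-diamine replaces it.

Step 1
Reactants: 1 methyl 6-methoxy-2-naphthoate
Product: 2 methyl 5-iodo-6-methoxy-2-naphthoate
Conditions: NIS, CF3CO2H (cat.), MeCN, rt
Reagents that add atoms: N-iodosuccinimide, O=C1CCC(=O)N1I
Why: Electrophilic aromatic iodination, in which the methoxy group directs to its α-neighbour C5′ and the ester deactivates the other ring; the handle for ring A is placed here because selective halogenation could not be relied on once an electron-rich dioxynaphthalene is present.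

Step 2
Reactants: 2 methyl 5-iodo-6-methoxy-2-naphthoate; 3 allylmagnesium bromide
Product: 4 4-(5-iodo-6-methoxynaphthalen-2-yl)hepta-1,6-dien-4-ol
Conditions: 3 (2.5 equiv), THF, −78 → 0 °C; aq. NH4Cl
Reagents that add atoms: allylmagnesium bromide 3, C=CC[Mg]Br
Why: Double Grignard addition to an ester, which is much faster than iodine–magnesium exchange because exchange would replace a stabilised allyl reagent with a more basic aryl one.

Step 3
Reactants: 4 4-(5-iodo-6-methoxynaphthalen-2-yl)hepta-1,6-dien-4-ol
Product: 5 1-(5-iodo-6-methoxynaphthalen-2-yl)cyclopent-3-en-1-ol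
Conditions: second-generation Grubbs catalyst (2 mol %), CH2Cl2, 40 °C
Reagents that add atoms: none
Why: Ring-closing metathesis of a diallyl carbinol to a cyclopent-3-enol, driven by loss of ethene and tolerant of free tertiary alcohols and aryl iodides.

Step 4
Reactants: 5 1-(5-iodo-6-methoxynaphthalen-2-yl)cyclopent-3-en-1-ol
Product: 6 meso-3-(5-iodo-6-methoxynaphthalen-2-yl)-6-oxabicyclo[3.1.0]hexan-3-ol (epoxide O cis to OH)
Conditions: VO(acac)2 (2 mol %), t-BuOOH (decane), CH2Cl2, 0 °C → rt
Reagents that add atoms: tert-butyl hydroperoxide, CC(C)(C)OO
Why: Hydroxyl-directed vanadium-catalysed epoxidation of a homoallylic alcohol, in which the bound peroxide is delivered to the face carrying OH, so a single meso diastereomer should form; step 6 needs this because the two diastereomers would lead to opposite enantiomers of the enone.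

Step 5
Reactants: 6 meso cis-epoxy alcohol
Product: 7 meso-3-(5-iodo-6-methoxynaphthalen-2-yl)-3-(triethylsilyloxy)-6-oxabicyclo[3.1.0]hexane (epoxide O cis to OSiEt3)
Conditions: Et3SiCl, imidazole, DMAP, DMF, 40 °C
Reagents that add atoms: chlorotriethylsilane, CC[Si](Cl)(CC)CC
Why: Standard silylation, in which the small silyl chloride reaches the tertiary alcohol under nucleophilic catalysis without a Lewis acid that could open the epoxide.

Step 6
Reactants: 7 meso silyloxy epoxide
Product: 8 (1R,4S)-4-(5-iodo-6-methoxynaphthalen-2-yl)-4-(triethylsilyloxy)cyclopent-2-en-1-ol (OH cis to OSiEt3)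
Conditions: (R)-1-(pyrrolidin-2-ylmethyl)pyrrolidine (1.7 equiv), n-BuLi (1.6 equiv), THF, 0 °C; then 7, 0 °C → rt; H2O
Reagents that add atoms: none
Why: Enantioselective syn-β-deprotonation of a meso epoxide by a chiral lithium amide (epoxide to allylic alcohol rearrangement, established for cis-4-silyloxycyclopentene oxides), in which the choice between the two enantiotopic CH2 groups decides on which side of the quaternary carbon the alkene lies and so makes C4 (S), while C1 (R) is the epoxide carbon that keeps its oxygen.

Step 7
Reactants: 8 (1R,4S)-allylic alcohol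
Product: 9 (S)-4-(5-iodo-6-methoxynaphthalen-2-yl)-4-(triethylsilyloxy)cyclopent-2-en-1-one
Conditions: MnO2 (activated), CH2Cl2, rt
Reagents that add atoms: none
Why: Allylic alcohol oxidation with MnO2 under neutral conditions that leave the silyl ether, the aryl iodide and C4 untouched.

Step 8
Reactants: 9 (S)-enone; 10 carbon disulfide
Product: 11 (S)-5-[bis(methylsulfanyl)methylidene]-4-(5-iodo-6-methoxynaphthalen-2-yl)-4-(triethylsilyloxy)cyclopent-2-en-1-one
Conditions: LiN(SiMe3)2 (2.2 equiv), THF, −78 °C; CS2, −78 → −20 °C; MeI, → rt
Reagents that add atoms: carbon disulfide 10, S=C=S; iodomethane, CI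
Why: Standard α-oxoketene dithioacetal synthesis, in which C5 is the only enolisable position, the soft electrophile CS2 is attacked through carbon and the ene-dithiolate is S-methylated twice, while β-loss of silyloxide is held back at low temperature because it would give a cyclopentadienone.

Step 9
Reactants: 11 dithioacetal; 12 naphthalene-1,8-diol
Product: 13 (S)-4-(5-iodo-6-methoxynaphthalen-2-yl)-5-(naphtho[1,8-de][1,3]dioxin-2-ylidene)-4-(triethylsilyloxy)cyclopent-2-en-1-one
Conditions: Cs2CO3, MeCN, 60 °C, argon stream
Reagents that add atoms: naphthalene-1,8-diol 12, Oc1cccc2cccc(O)c12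
Why: Twofold addition–elimination (vinylic substitution) on an α-oxoketene dithioacetal by a bis-nucleophile, in which the second displacement is intramolecular and closes the six-membered ring F, the volatile thiol is swept out, and C3 is shielded from conjugate addition by the neighbouring quaternary carbon.

Step 10
Reactants: 13 (S)-naphthodioxinylidene cyclopentenone
Product: 16 (4R,5S)-spiroketal enone (ring D closed; ketal carbon on C1′; H-5 cis to OSiEt3; I at C5′; OMe at C6′), via O-silylated naphthodioxinylium triflate 14 (not isolated), via trimethylsilyl dienol ether 15 (not isolated)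
Conditions: Me3SiOTf (3 equiv), 2,6-di-tert-butyl-4-methylpyridine (1.5 equiv), CH2Cl2 (0.01 M), −40 °C → rt; then aq. citric acid, THF, 0 °C
Reagents that add atoms: none
Why: Proposed new method: Me3SiOTf silylates the carbonyl oxygen of the push–pull ketene acetal, which turns the exocyclic acetal carbon into C2 of the naphthodioxinylium ion 14; C1′, held close by the quaternary C4, adds to this carbon, the hindered pyridine removes the arenium proton irreversibly, and dienol ether 15 is hydrolysed on work-up. The closest known reaction types are intramolecular Friedel–Crafts alkylations by oxocarbenium and 1,3-dioxolan-2-ylium ions, Lewis-acid arylations with catechol dichloromethylene ether and acid-promoted arylations of ketene acetals, whereas capture of a vinylogous, siloxy-bearing diaryloxycarbenium ion by a non-activated arene carbon has not been described. Ring D closes 5-exo-trig at the electrophile, since the C–O π bonds that are consumed lie outside the new ring, which makes it an indane-type closure of a 3-arylpropyl cation. The only new stereocentre, C5, is set when 15 is protonated: the D/E bicyclo[3.3.0] unit can only be cis-fused, so the proton arrives on the convex face that carries OSiEt3 and the configuration of C4 decides. The step needs C1′ over C3′ (the α-position gives the better stabilised arenium ion, and the buffered medium keeps the closure under kinetic control), intramolecular over intermolecular attack (iodine blocks C5′, the most nucleophilic carbon of the methoxynaphthalene, and the solution is dilute), and survival of the tertiary silyl ether (its ionisation would place a cyclopentadienone-type cation next to an already cationic unit). The two aryloxy groups share their lone pairs with the naphthalene and donate less than alkoxy groups would, which should leave the cation electrophilic enough.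

Step 11
Reactants: 16 (4R,5S)-spiroketal enone; 17 ethynyltrimethylsilane; 18 carbon monoxide
Product: 19 (4R,5S)-spiroketal enone bearing a 3-(trimethylsilyl)propynoyl group at C5′ in place of iodine
Conditions: PdCl2(PPh3)2 (5 mol %), CuI (2 mol %), CO (1 atm), Et3N, THF, rt
Reagents that add atoms: ethynyltrimethylsilane 17, C#C[Si](C)(C)C; carbon monoxide 18, [C-]#[O+]
Why: Carbonylative Sonogashira coupling, which runs with aryl iodides at room temperature under one atmosphere of CO, the ortho and peri neighbours of C5′ slowing direct alkynylation more than CO insertion.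

Step 12
Reactants: 19 silylated ynone
Product: 20 (4R,5S)-spiroketal enone bearing a propynoyl group at C5′
Conditions: AgNO3 (20 mol %), acetone/H2O, rt
Reagents that add atoms: none
Why: Silver-catalysed protiodesilylation of a C(sp)–SiMe3 bond under neutral conditions that spare the O-silyl ether and keep base away from the β-aryloxy ketone.

Step 13
Reactants: 20 terminal ynone
Product: 21 O-methyl-O-triethylsilyl spiropreussione B (9-methoxyphenalenone; ring A closed)
Conditions: [(JohnPhos)Au(NCMe)]SbF6 (JohnPhos = 2-(di-tert-butylphosphino)biphenyl; 5 mol %), 4 Å MS, ClCH2CH2Cl, 60 °C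
Reagents that add atoms: none
Why: Intramolecular hydroarylation of a gold-activated ynone (6-endo-dig, Michael polarity, as known for aryl alkynoates and alkynones), in which the ortho position is blocked by OMe so that only the peri carbon C4′ reaches the β-carbon, and addition of the methoxy oxygen stays reversible as long as no nucleophile removes its methyl group.

Step 14
Reactants: 21 O-methyl-O-triethylsilyl spiropreussione B
Product: 23 spiropreussione B, via O-triethylsilyl spiropreussione B 22 (not isolated)
Conditions: MgI2·OEt2, toluene/Et2O, 50 °C; then 2 M HCl, THF, rt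
Reagents that add atoms: none
Why: Chelation-assisted ether cleavage, in which magnesium sits between the phenalenone carbonyl and the neighbouring methoxy oxygen and iodide removes the methyl group of what is a vinylogous ester, after which dilute acid hydrolyses the triethylsilyl ether without ionising C4, whose cation would be destabilised by the enone.

**Compound list**

1 | methyl 6-methoxy-2-naphthoate | COC(=O)c1ccc2cc(OC)ccc2c1 | starting material
2 | methyl 5-iodo-6-methoxy-2-naphthoate | COC(=O)c1ccc2c(I)c(OC)ccc2c1 | intermediate
3 | allylmagnesium bromide | C=CC[Mg]Br | starting material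
4 | 4-(5-iodo-6-methoxynaphthalen-2-yl)hepta-1,6-dien-4-ol | COc1ccc2cc(ccc2c1I)C(O)(CC=C)CC=C | intermediate
5 | 1-(5-iodo-6-methoxynaphthalen-2-yl)cyclopent-3-en-1-ol | COc1ccc2cc(ccc2c1I)C1(O)CC=CC1 | intermediate
6 | meso-3-(5-iodo-6-methoxynaphthalen-2-yl)-6-oxabicyclo[3.1.0]hexan-3-ol, epoxide O cis to OH | COc1ccc2cc(ccc2c1I)[C@]1(O)C[C@H]2O[C@H]2C1 | intermediate
7 | triethylsilyl ether of 6, epoxide O cis to OSiEt3 | COc1ccc2cc(ccc2c1I)[C@]1(O[Si](CC)(CC)CC)C[C@H]2O[C@H]2C1 | intermediate
8 | (1R,4S)-4-(5-iodo-6-methoxynaphthalen-2-yl)-4-(triethylsilyloxy)cyclopent-2-en-1-ol | COc1ccc2cc(ccc2c1I)[C@@]1(O[Si](CC)(CC)CC)C=C[C@H](O)C1 | intermediate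
9 | (S)-4-(5-iodo-6-methoxynaphthalen-2-yl)-4-(triethylsilyloxy)cyclopent-2-en-1-one | COc1ccc2cc(ccc2c1I)[C@@]1(O[Si](CC)(CC)CC)C=CC(=O)C1 | intermediate
10 | carbon disulfide | S=C=S | starting material
11 | (S)-5-[bis(methylsulfanyl)methylidene]-4-(5-iodo-6-methoxynaphthalen-2-yl)-4-(triethylsilyloxy)cyclopent-2-en-1-one | COc1ccc2cc(ccc2c1I)[C@@]1(O[Si](CC)(CC)CC)C=CC(=O)C1=C(SC)SC | intermediate
12 | naphthalene-1,8-diol | Oc1cccc2cccc(O)c12 | starting material
13 | (S)-4-(5-iodo-6-methoxynaphthalen-2-yl)-5-(naphtho[1,8-de][1,3]dioxin-2-ylidene)-4-(triethylsilyloxy)cyclopent-2-en-1-one (key-step precursor) | COc1ccc2cc(ccc2c1I)[C@@]1(O[Si](CC)(CC)CC)C=CC(=O)C1=C4Oc2cccc3cccc(O4)c23 | intermediate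
14 | naphtho[1,8-de][1,3]dioxin-2-ylium triflate carrying at C2 the 1-(trimethylsilyloxy)cyclopenta-1(5),2-dien-5-yl unit derived from 13 | COc1ccc2cc(ccc2c1I)[C@@]1(O[Si](CC)(CC)CC)C=CC(O[Si](C)(C)C)=C1C4=[O+]c2cccc3cccc(O4)c23.[O-]S(=O)(=O)C(F)(F)F | intermediate
15 | trimethylsilyl dienol ether of 16 (C1=C5, C2=C3; ring D closed) | COc1ccc2c(c1I)ccc3c2C1(Oc2cccc4cccc(c24)O1)C1=C(O[Si](C)(C)C)C=C[C@]31O[Si](CC)(CC)CC | intermediate
16 | (4R,5S)-spiroketal enone: 5′-iodo-6′-methoxynaphthalene fused through C1′/C2′ to ring D, ketal carbon spiro to the naphthodioxine, H-5 cis to OSiEt3 (key-step product) | COc1ccc2c(c1I)ccc3c2C1(Oc2cccc4cccc(c24)O1)[C@@H]1C(=O)C=C[C@]31O[Si](CC)(CC)CC | intermediate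
17 | ethynyltrimethylsilane | C#C[Si](C)(C)C | starting material
18 | carbon monoxide | [C-]#[O+] | starting material
19 | analogue of 16 with a 3-(trimethylsilyl)propynoyl group at C5′ | COc1ccc2c(c1C(=O)C#C[Si](C)(C)C)ccc3c2C1(Oc2cccc4cccc(c24)O1)[C@@H]1C(=O)C=C[C@]31O[Si](CC)(CC)CC | intermediate
20 | analogue of 16 with a propynoyl group at C5′ | COc1ccc2c(c1C(=O)C#C)ccc3c2C1(Oc2cccc4cccc(c24)O1)[C@@H]1C(=O)C=C[C@]31O[Si](CC)(CC)CC | intermediate
21 | O-methyl-O-triethylsilyl spiropreussione B | O=C1C=Cc2cc3c(c4ccc(OC)c1c24)C1(Oc2cccc4cccc(c24)O1)[C@@H]1C(=O)C=C[C@]31O[Si](CC)(CC)CC | intermediate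
22 | O-triethylsilyl spiropreussione B | O=C1C=Cc2cc3c(c4ccc(O)c1c24)C1(Oc2cccc4cccc(c24)O1)[C@@H]1C(=O)C=C[C@]31O[Si](CC)(CC)CC | intermediate
23 | spiropreussione B, carbinol carbon (R), ring-fusion CH (S), H and OH cis | O=C1C=Cc2cc3c(c4ccc(O)c1c24)C1(Oc2cccc4cccc(c24)O1)[C@@H]1C(=O)C=C[C@]31O | target

**Step count and risks**

Total steps: 14. Longest linear sequence: 14 (from 1). Compounds 3, 10, 12, 17 and 18 are purchased.

Step 10 (new method).
- **What may go wrong:** the arene attack may be too slow for a cation tempered by one siloxy and two aryloxy donors. Alkylation of the electron-rich dioxynaphthalene of already formed product, closure at the β-carbon C3′, or gradual loss of the tertiary silyloxy group could then take over.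
- **Fallback:** it uses known reactions only, making the aryl–carbon bond by acylation and building the ketal afterwards, and it sets out from dithioacetal 11.
- Partial acid hydrolysis (aq. CF3CO2H, CH2Cl2, 0 °C), a standard reaction of α-oxoketene dithioacetals, should give the S-methyl β-keto thioester F1.
- Thiophilic activation with AgOTf and the hindered pyridine frees an acylium or acylketene equivalent far more electrophilic than 14. This closes ring D by intramolecular Friedel–Crafts acylation at C1′ to the tetracyclic 1,3-diketone F2.
- Acid-catalysed ketalisation with diol 12 (TsOH, toluene, molecular sieves) is the usual entry to naphthodioxine spiroketals. It should occur at the aryl ketone carbon, the terminus of the enolised vinylogous acid, and it returns to the route at 16.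

Step 9.
- **What may go wrong:** displacement at a hindered, singly activated ketene dithioacetal may be sluggish. Addition of the released thiolate to the enone and air oxidation of the diol would compete.
- **Fallback:** it sets out from enone 9 and diol 12 and bypasses 11.
- Diol 12 is transesterified with tetramethyl orthocarbonate (cat. TsOH, toluene, methanol distilled off) to the cyclic orthocarbonate 2,2-dimethoxynaphtho[1,8-de][1,3]dioxine F3.
- Enone 9 is converted by soft enolisation (Me3SiOTf, Et3N, CH2Cl2, 0 °C) into the cross-conjugated trimethylsilyl dienol ether F4.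
- A Mukaiyama-type coupling (cat. Me3SiOTf, CH2Cl2, −78 °C) joins C5 to the methoxydioxinylium ion derived from the orthocarbonate. The resulting β-keto orthoester loses methanol on addition of Et3N, which rejoins the route at 13.

Step 13.
- **What may go wrong:** the methoxy oxygen may capture the activated alkyne and then lose its methyl group, or the terminal alkyne may deactivate the catalyst. Either would replace C–C bond formation at a peri carbon that is only weakly activated.
- **Fallback:** it sets out from ynone 20.
- Hydroiodination (LiI, AcOH, MeCN, rt), known to convert terminal ynones into Z-configured β-iodoenones, should give the (Z)-β-iodovinyl ketone F5.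
- An intramolecular palladium-catalysed direct C–H alkenylation (Pd(OAc)2, PCy3·HBF4, KOAc, DMA, 90 °C) then acts at C4′, the only C–H bond within reach of the vinylpalladium unit. It closes ring A with retention of the alkene geometry and rejoins the route at 21.

**Further compounds**

F1 | step 10 | S-methyl (4R,5S)-4-(5-iodo-6-methoxynaphthalen-2-yl)-1-oxo-4-(triethylsilyloxy)cyclopent-2-ene-5-carbothioate (route numbering; thioester cis to aryl) | CSC(=O)[C@@H]1C(=O)C=C[C@]1(O[Si](CC)(CC)CC)c1ccc2c(I)c(OC)ccc2c1
F2 | step 10 | (4R,5S)-tetracyclic 1,3-diketone (analogue of 16 with C=O in place of the ketal carbon) | COc1ccc2c(c1I)ccc3c2C(=O)[C@@H]1C(=O)C=C[C@]31O[Si](CC)(CC)CC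
F3 | step 9 | 2,2-dimethoxynaphtho[1,8-de][1,3]dioxine | COC1(OC)Oc2cccc3cccc(O1)c23
F4 | step 9 | (R)-5-(5-iodo-6-methoxynaphthalen-2-yl)-5-(triethylsilyloxy)-2-(trimethylsilyloxy)cyclopenta-1,3-diene | COc1ccc2cc(ccc2c1I)[C@@]1(O[Si](CC)(CC)CC)C=CC(O[Si](C)(C)C)=C1
F5 | step 13 | analogue of 16 with a (Z)-3-iodopropenoyl group at C5′ | COc1ccc2c(c1C(=O)/C=C\I)ccc3c2C1(Oc2cccc4cccc(c24)O1)[C@@H]1C(=O)C=C[C@]31O[Si](CC)(CC)CC
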